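All runs stem from a simulated flask with made-up constants; noise was put on by code.

- You cannot take more target out of a flask than its charges can pay for, and here the price may be double. With the main step alone, dissolved solid electrophile meets nucleophile one to one, so 11.0 mM of nucleophile against 10 mM of solid pays for the whole charge.

| flask | solid electrophile | nucleophile | free base | remark | time |
|---|---|---|---|---|---|
| elm | 10 mM | 11 mM | 19 mM | run made earlier |  |
| south | 10 mM | 11.0 mM | 10.0 mM |  | 6.0 d |
| north-east | 10 mM | 11.0 mM | 20.0 mM |  | 6.0 d |
| north-west | 10 mM | 11.0 mM | 5.00 mM |  | 6.0 d |

elm run (percent of the solid electrophile charged)

| time / d | solid electrophile / % | target / % |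
|---|---|---|
| 0.625 | 69.4 | 9.4 |
| 1.25 | 49.8 | 25.3 |
| 1.67 | 41.2 | 36.1 |
| 2.50 | 23.2 | 52.2 |
| 3.00 | 13.8 | 58.9 |

(scatter of a reading: 1 percentage point)

- at the start none of the solid electrophile is in solution
- what has only dissolved of solid electrophile counts as not reacted
- no earlier run changes the charge of free base; that part of a forecast is a guess

- part of the solid electrophile that has reacted (what has only dissolved counts as not reacted) at the end, south
- part of the solid electrophile that has reacted (what has only dissolved counts as not reacted) at the end, north-east
- part of the solid electrophile that has reacted (what has only dissolved counts as not reacted) at the end, north-west
- what raising the concentration of free base from its lowest to its highest value here does to the part of the solid electrophile that has reacted (what has only dissolved counts as not reacted) (changes below 5 percentage points count as none) (it rises / it falls / no change)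

- Now add, as my own assumption, that each target frees one acid, which a free base or a nucleophile must take up. Divide the rate at which these takers are used by the rate at which target appears, and time drops out: 2 takers go per target, one nucleophile consumed and one taker bound.
- Define the ceiling X as nucleophile plus free base charged, over 2 times the solid charged; for north-west X is 80.0%, the taker ceiling. In south X is 105% and in north-east 155%, both above the whole charge of solid, so on this reckoning the takers set no stop in those two flasks.
- Last add the road through solution: at 3.00 d the elm run has 27.3% of its charge neither solid nor target, which I read as dissolved and waiting. Its target rose by 0.208 /d of the charge with 19 mM of free base, and that pace, if it held in north-west, would bring that flask to X in 3.85 d, sooner than 6.0 d; the pace should fall as nucleophile goes, so my own reckoning puts north-west somewhat below X at 6.0 d.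
- The forecast gives 82% for south, 85% for north-east and 60% for north-west, with the trend it rises, on the ground that at low base “acid protonates the nucleophile, so the reaction slows or stalls”. Its north-west value lies 20 percentage points under my X, so there the forecast and my reckoning differ.
- The flask gives 77.4% in south, 82.6% in north-east and 70.5% in north-west, so the trend is it rises, by 12 points. North-west stands below X and still has 14.6% of its own free base unbound at 6.00 d. At 60.0 d it has reached 82.6%, past X, and 0.573 mM of acid set free stands untaken; adding that to the numerator of X gives 82.9%.

    electrophile + nucleophile → acid set free + target (k = 5.70 /M/h)
    nucleophile + acid set free ⇌ protonated nucleophile, settled at all times (K = 3.00 × 10⁵ /M)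
    acid set free + free base ⇌ salt of the base, settled at all times (K = 3.30 × 10⁵ /M)
    free base ⇌ dormant form (K = 0.540, k = 0.0300 /h)
    solid electrophile ⇌ electrophile, rate k5*(cs5 - [electrophile]) while solid is left; crystals form when [electrophile] > cs5 (solubility = 3.50 mM, k = 0.0920 /h)

- Take the neighbour flask that is north-west with 27 mM of nucleophile in place of 11.0 mM: X is 160%, above the whole charge of solid, so on this reckoning the takers should set no stop. It gives 99.9% with 33% of its nucleophile still unbound, and its limiting reagent is the solid electrophile.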